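Remark on the chemistry: the target is achiral. The flavanones 12 and 18 and the bis-epoxide 21 form as racemates or diastereomer mixtures and lose their stereocentres within the same step. LiN(iPr)2 and Mg(OMe)2 are taken as commercial solutions.

Numbering key: 1–4 starting materials and their protected forms; 5 diaryl ether aldehyde; 6 Weinreb cinnamamide; 7 4-methoxy-6-methyl-2H-pyran-2-one; 8 its lithio derivative; 9 pyranone ketone (precursor of the key step); 10 ring-opened ester; 11 chalcone (product of the key step); 12–14 unit 1 flavanone, flavone acetal, flavone aldehyde; 15, 16 acetophenone for unit 2; 17 chalcone of unit 2; 18 flavanone; 19 bis-flavone; 20 fully protected bis-flavone; 21 bis-epoxide; 22 protected bis-flavonol; 23 target.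

## Analysis of the target

Compound 23 is made of two 3-hydroxy-2-aryl-4H-chromen-4-ones (flavonols) joined by a diaryl ether oxygen between C4' of one ring B and C4' of the other. Unit 1 is the 3,5,3'-trihydroxy-7-methoxy half and unit 2 the 3,5,7-trihydroxy-3'-methoxy half. There is no stereocentre, so only the E geometry of open-chain intermediates has to be watched, and it disappears on ring closure. The 3-hydroxy-4-pyranone enols and the electron-rich rings A are oxidised easily in base and air, and C2 of each chromenone is open to hydroxide, so the free polyphenol should appear only in the last step. The difficulty is differentiation of oxygens. Nine oxygen substituents sit on the periphery, only two of them are methylated, and the two rings A differ: O7 is methylated and O5 free in unit 1, while both are free in unit 2. In addition, each flavonol has a 5-oxygen, the pattern for which direct oxidative cyclisation of a chalcone to a flavonol tends to give aurones. The strategy rests on ring A of unit 1 (C4a, C5, C6, C7, C8, C8a). It is a phloroglucinol methylated at one oxygen only, and all six of its carbons, with the methyl ether already at the future C7, are present in pyranone 7.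

## Retrosynthetic reasoning

23 from 22. The last disconnection cuts four benzyl–oxygen bonds (O5 and O3' of unit 1, O5 and O7 of unit 2). Hydrogenolysis is the only deprotection that leaves the two methyl ethers, the diaryl ether and the enolic C3 hydroxyls alone, so every temporary group in the route is a benzyl ether.

22 from 20 and 19. Both C3–O bonds are cut together. Electrophilic oxygen transfer to C2=C3 of a flavone, followed by acid isomerisation of the epoxide, is the dependable way to a 5-oxygenated flavonol. It is placed after both chromenones exist because the oxidant would attack an aldehyde or an acetal C–H, and neither is left in 20. One operation then serves both halves. Benzylation of the chelated O5 of unit 1 (19 to 20) removes the last free phenol before the oxidation.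

19 from 17, and 17 from 14 and 16. Unit 2 is opened at O1–C2 and then at the enone double bond, which leads to aldehyde 14 and acetophenone 16. The aldol condensation has to work on an aldehyde that already carries the unit 1 flavone. That flavone is kept as its 5-phenoxide, which makes the chromenone less electrophilic toward hydroxide.

14 from 11. Unit 1 is opened at O1–C2, and the aldehyde is put back under its dimethyl acetal. The forward step closes the pyranone ring, dehydrogenates it and sets the aldehyde free in one flask. The acetal therefore only has to survive basic steps.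

11 from 9 (through 10). The bond between C4a and a neighbouring oxygen-bearing ring carbon of ring A is cut. This unravels the aromatic ring into a chain that is stored as pyranone 9. Cutting here means the O7 methyl group and the two free phenols never have to be told apart by protection or selective demethylation, and the cinnamoyl unit is already attached at the right carbon. The forward reaction must open the lactone, choose Claisen over aldol folding, and aromatise.

9 from 6 and 7 (through 8). The bond between the side-chain methylene and the ketone carbon is cut. Pyranone 7 is deprotonated at its methyl group and acylated by the N-methoxy-N-methylamide 6, which delivers the cinnamoyl unit without over-addition.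

6 from 5, and 5 from 2 and 4. The alkene of 6 comes from a phosphonate olefination of aldehyde 5. The diaryl ether C–O bond of 5 is cut on the side of the ring that carries the formyl group, because a para formyl group activates a fluoride for aromatic substitution. The other aldehyde is masked in 4, so 5 has a single reactive carbonyl. Compounds 2 and 4 are one step from 1 and 3.

## Alternatives that were turned down

Alternative 1: Ring B of unit 1 would be built by cycloaddition, with the C2'–C3' and C1'–C6' bonds cut back to the 3-aryloxyfuran A1, which carries the fully protected unit 2, and methyl propiolate A2. In the forward step A1 and A2 would undergo a Diels–Alder reaction. The oxanorbornadiene would open and tautomerise, and the bridge oxygen would become the C3' hydroxyl of the benzoate A3. In its favour, the 3'-hydroxyl arises unprotected and next to the ether oxygen, and the donor–acceptor pairing of furan C2 with the alkyne CH fixes the orientation. On this point the alternative is stronger than the chosen route, which carries a benzyl ether from step 1 to the end. Against it, ring B is an ordinary trisubstituted benzene that compound 1 supplies ready-made, so the key step would solve no real problem of the target. A1 needs an ether bond to C3 of a furan, which has no reliable nucleophilic or electrophilic entry with a hindered ortho-methoxyphenol. The bridge can also open toward either bridgehead, and the wrong mode gives a salicylate isomer. After A3, the whole of unit 1 (rings A and C, the O7/O5 distinction and the C3 hydroxyl) would still have to be made from an ester. The chosen strategy spends its key step on that very distinction and reaches its precursor 9 in five ordinary steps.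

Alternative 2: Here the O1–C8a bond and the C5–O and C7–O bonds of unit 2 would be cut, back to the 2-benzyloxy-1,3-diketone A4 with a 2,4,6-trifluorophenyl ketone. A mild carbonate base would close ring C by attack of the enolate oxygen on an ortho C–F carbon. Sodium benzyloxide A5 in the same flask would then replace the fluorides at C5 and C7 to give A6. In its favour, the two ortho fluorides are equivalent, the C3 oxygen is carried in from the start, and the route is convergent. On the C3 oxygen and on convergence it is stronger than the chosen route, which needs a late double oxidation. Against it, the first alkoxide that enters deactivates the ring for the second exchange. Forcing conditions with excess A5 invite conjugate attack at C2 of either chromenone, and the finished unit 1 is present at that point. Making A4 requires C-acylation of an α-alkoxy ketone enolate with a polyfluorobenzoyl halide, where O-acylation and para-fluoride displacement compete. Most important, unit 1 in A6 is a 5,7-dimethyl ether. The end of the route therefore needs a selective cleavage of the O5 methyl group by a Lewis acid in the presence of the O7 and O3' methyl ethers, which is a selectivity problem the route creates for itself. The chosen strategy has no demethylation at all, because O5 is born free and O7 is born methylated.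

Alternative 3: Both C2–C3 bonds would be cut at once, back to the diaryl ether diester A7, in which each carboxyl is esterified with a 2-(benzyloxyacetyl)phenol. In the forward step base would turn both benzyloxymethyl ketones into enolates, each would take over its neighbouring aroyl group (double Baker–Venkataraman transfer) to give the bis-diketone A8, and acid would then close both rings C. In its favour, the acyl transfer is reliable, both C3 oxygens are present from the start, and both halves are advanced in one operation. In convergence and in the C3 oxygens it is stronger than the chosen route. Against it, A7 is unsymmetrical, so the two carboxyl groups of the diacid must be told apart and esterified one after the other. Each of the two ω-benzyloxyacetophenones is itself a multistep compound. Aryl esters can exchange between the two halves under the basic conditions. Unit 1 again arrives as the 5,7-dimethyl ether (see A8) and needs the same selective demethylation as in alternative 2. The chosen strategy has a longer endgame, but the methylation pattern of ring A is fixed by construction and needs no selective reagent.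

Key step: step 6

## Route

Step 1
Reactants: 1 4-fluoro-3-hydroxybenzaldehyde
Product: 2 3-(benzyloxy)-4-fluorobenzaldehyde
Conditions: BnBr, K2CO3, DMF, rt
Reagents that add atoms: benzyl bromide, BrCc1ccccc1
Why: Williamson etherification of the phenol; the aldehyde and the aryl fluoride are inert to carbonate at room temperature, and the free phenoxide, which would shut down the later substitution, is removed.

Step 2
Reactants: 3 vanillin (4-hydroxy-3-methoxybenzaldehyde)
Product: 4 4-(dimethoxymethyl)-2-methoxyphenol
Conditions: HC(OMe)3, MeOH, TsOH·H2O (cat.), rt; then K2CO3, evaporate, use crude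
Reagents that add atoms: trimethyl orthoformate, COC(OC)OC
Why: Acid-catalysed acetalisation driven by the orthoformate; the para-hydroxy acetal is acid-labile, so the acid is quenched with base before concentration and the phenol is carried on without chromatography.

Step 3
Reactants: 2 3-(benzyloxy)-4-fluorobenzaldehyde; 4 4-(dimethoxymethyl)-2-methoxyphenol
Product: 5 3-(benzyloxy)-4-[4-(dimethoxymethyl)-2-methoxyphenoxy]benzaldehyde
Conditions: K2CO3, DMSO, 100 °C, N2
Reagents that add atoms: none
Why: Nucleophilic aromatic substitution (addition–elimination) of fluoride para to the formyl group by the phenoxide of 4; acetals are inert to carbonate, so 5 has one free and one masked aldehyde.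

Step 4
Reactants: 5 3-(benzyloxy)-4-[4-(dimethoxymethyl)-2-methoxyphenoxy]benzaldehyde
Product: 6 (2E)-3-{3-(benzyloxy)-4-[4-(dimethoxymethyl)-2-methoxyphenoxy]phenyl}-N-methoxy-N-methylprop-2-enamide
Conditions: (EtO)2P(O)CH2C(O)N(OMe)Me, NaH, THF, 0 °C to rt
Reagents that add atoms: diethyl [2-(methoxy(methyl)amino)-2-oxoethyl]phosphonate, CCOP(=O)(OCC)CC(=O)N(C)OC
Why: Horner–Wadsworth–Emmons olefination with a stabilised phosphonate gives the E-cinnamamide under thermodynamic control; the acetal, benzyl ether and diaryl ether are stable to the base.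

Step 5
Reactants: 6 (2E)-3-{3-(benzyloxy)-4-[4-(dimethoxymethyl)-2-methoxyphenoxy]phenyl}-N-methoxy-N-methylprop-2-enamide; 7 4-methoxy-6-methyl-2H-pyran-2-one
Product: 9 6-[(3E)-4-{3-(benzyloxy)-4-[4-(dimethoxymethyl)-2-methoxyphenoxy]phenyl}-2-oxobut-3-en-1-yl]-4-methoxy-2H-pyran-2-one, via lithiated pyranone 8 (not isolated)
Conditions: 7 (2.2 equiv), LiN(iPr)2 (LDA, 2.2 equiv), THF, −78 °C; then 6, −78 to −40 °C; aq. NH4Cl
Reagents that add atoms: none
Why: The hindered amide base deprotonates the C6 methyl group of 7 to the vinylogous enolate 8, which adds 1,2 to the Weinreb amide (acylation of a carbanion). The chelated tetrahedral adduct persists until the quench, so the acidic methylene of 9 is not exposed to the nucleophile and no second addition occurs.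

Step 6
Reactants: 9 6-[(3E)-4-{3-(benzyloxy)-4-[4-(dimethoxymethyl)-2-methoxyphenoxy]phenyl}-2-oxobut-3-en-1-yl]-4-methoxy-2H-pyran-2-one
Product: 11 (2E)-3-{3-(benzyloxy)-4-[4-(dimethoxymethyl)-2-methoxyphenoxy]phenyl}-1-(2,6-dihydroxy-4-methoxyphenyl)prop-2-en-1-one, via ring-opened diketo ester 10 (not isolated)
Conditions: Mg(OMe)2 (8 equiv), MeOH–THF, reflux, N2; cold aq. NH4Cl
Reagents that add atoms: none
Why: Methoxide adds to the lactone carbonyl of 9 and the ring opens to the methyl ester 10 (chain numbering: C1 ester, C2=C3 enol ether, C5 and C7 ketones), in which the ester and the C4 methylene stay on the same side of the double bond as they were in the ring. The 5,7-diketone is held as a magnesium chelate and its central carbon C6 attacks the ester carbonyl in a Claisen (Dieckmann-type) condensation; loss of methoxide and enolisation give the aromatic ring A. The closest known reaction type is the magnesium-alkoxide-induced Claisen cyclisation of 3,5,7-triketo esters and of 6-(2-oxoalkyl)-2-pyranones to acylphloroglucinols. The ring closes in the 6-exo-trig mode and no stereocentre is formed. The selectivity needed is C-acylation from C6 and not aldol closure from C2 onto the C7 ketone; C2 is a vinylic enol ether carbon and cannot act as a nucleophile unless the double bond first leaves conjugation, and chelation of the diketone by Mg2+ keeps the nucleophilic site at C6 and damps retro-Claisen cleavage. The enol ether carbon C3 becomes C7 of the flavonoid with its methyl group in place, and the ester carbon and the C5 ketone carbon become the two phenolic carbons, so the O7-methyl/O5-free pattern arises without a protecting group. The acetal, the benzyl ether and the diaryl ether are stable to the alkoxide. Reversible methoxide addition to the enone and partial closure to flavanone 12 do no harm, because step 7 converts chalcone and flavanone alike.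

Step 7
Reactants: 11 (2E)-3-{3-(benzyloxy)-4-[4-(dimethoxymethyl)-2-methoxyphenoxy]phenyl}-1-(2,6-dihydroxy-4-methoxyphenyl)prop-2-en-1-one
Product: 14 4-[2-(benzyloxy)-4-(5-hydroxy-7-methoxy-4-oxo-4H-chromen-2-yl)phenoxy]-3-methoxybenzaldehyde, via flavanone acetal 12 (not isolated), via flavone acetal 13 (not isolated)
Conditions: I2 (0.1 equiv), DMSO, 120 °C; then 1 M HCl, THF, rt
Reagents that add atoms: water, O
Why: Intramolecular oxa-Michael addition of a phenol gives flavanone 12, and α-iodination with loss of HI gives the flavone while the sulfoxide regenerates I2 (oxidative cyclisation of a 2'-hydroxychalcone). The two phenols are equivalent, so only one flavone can form, and a catalytic amount of I2 limits iodination of the electron-rich ring A. The acid treatment completes hydrolysis of the dimethyl acetal, which has done its work.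

Step 8
Reactants: 15 1-(2,4,6-trihydroxyphenyl)ethanone
Product: 16 1-[2,4-bis(benzyloxy)-6-hydroxyphenyl]ethanone
Conditions: BnBr (2.05 equiv), K2CO3, DMF, rt to 40 °C
Reagents that add atoms: benzyl bromide, BrCc1ccccc1
Why: Williamson etherification; after the para and one ortho hydroxyl have reacted, the remaining ortho hydroxyl is hydrogen-bonded to the ketone and is left free with two equivalents of halide.

Step 9
Reactants: 14 4-[2-(benzyloxy)-4-(5-hydroxy-7-methoxy-4-oxo-4H-chromen-2-yl)phenoxy]-3-methoxybenzaldehyde; 16 1-[2,4-bis(benzyloxy)-6-hydroxyphenyl]ethanone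
Product: 17 2-{3-(benzyloxy)-4-[4-((1E)-3-[2,4-bis(benzyloxy)-6-hydroxyphenyl]-3-oxoprop-1-en-1-yl)-2-methoxyphenoxy]phenyl}-5-hydroxy-7-methoxy-4H-chromen-4-one
Conditions: KOH (aq.), EtOH–THF, rt, Ar
Reagents that add atoms: none
Why: Claisen–Schmidt aldol condensation of the methyl ketone with the non-enolisable aldehyde gives the E-enone. The unit 1 flavone is present as its 5-phenoxide, which lowers the electrophilicity of C2 toward hydroxide at room temperature.

Step 10
Reactants: 17 2-{3-(benzyloxy)-4-[4-((1E)-3-[2,4-bis(benzyloxy)-6-hydroxyphenyl]-3-oxoprop-1-en-1-yl)-2-methoxyphenoxy]phenyl}-5-hydroxy-7-methoxy-4H-chromen-4-one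
Product: 19 5,7-bis(benzyloxy)-2-{4-[2-(benzyloxy)-4-(5-hydroxy-7-methoxy-4-oxo-4H-chromen-2-yl)phenoxy]-3-methoxyphenyl}-4H-chromen-4-one, via unit 2 flavanone 18 (not isolated)
Conditions: I2 (0.1 equiv), DMSO, 120 °C
Reagents that add atoms: none
Why: The same oxidative cyclisation as in step 7 (oxa-Michael closure, then iodine-mediated dehydrogenation); only one ortho hydroxyl is free, so ring C closes in one direction, and the finished flavone of unit 1 is inert to the conditions.

Step 11
Reactants: 19 5,7-bis(benzyloxy)-2-{4-[2-(benzyloxy)-4-(5-hydroxy-7-methoxy-4-oxo-4H-chromen-2-yl)phenoxy]-3-methoxyphenyl}-4H-chromen-4-one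
Product: 20 5,7-bis(benzyloxy)-2-{4-[2-(benzyloxy)-4-(5-(benzyloxy)-7-methoxy-4-oxo-4H-chromen-2-yl)phenoxy]-3-methoxyphenyl}-4H-chromen-4-one
Conditions: BnBr, K2CO3, Bu4NI (cat.), DMF, 70 °C
Reagents that add atoms: benzyl bromide, BrCc1ccccc1
Why: Williamson etherification of the chelated 5-hydroxyl, which needs heat; it removes the last free phenol before the oxidation and would also re-benzylate any O5 of unit 2 that lost its benzyl group to HI in step 10.

Step 12
Reactants: 20 5,7-bis(benzyloxy)-2-{4-[2-(benzyloxy)-4-(5-(benzyloxy)-7-methoxy-4-oxo-4H-chromen-2-yl)phenoxy]-3-methoxyphenyl}-4H-chromen-4-one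
Product: 22 5,7-bis(benzyloxy)-2-{4-[2-(benzyloxy)-4-(5-(benzyloxy)-3-hydroxy-7-methoxy-4-oxo-4H-chromen-2-yl)phenoxy]-3-methoxyphenyl}-3-hydroxy-4H-chromen-4-one, via bis-epoxide 21 (not isolated)
Conditions: DMDO (acetone solution, excess, in portions), CH2Cl2, 0 °C to rt; evaporate; then TsOH·H2O (cat.), CH2Cl2, rt
Reagents that add atoms: dimethyldioxirane, CC1(C)OO1
Why: Dioxirane epoxidation of both C2=C3 bonds under neutral conditions, followed by acid-catalysed opening of each 2,3-epoxyflavanone at C2 (cation stabilised by O1 and the aryl group) and loss of H3 to the 3-hydroxyflavone. Substrates of this kind, flavones whose phenols are all benzyl or methyl ethers, are the ones on which this two-stage hydroxylation is established, and the stereocentres of 21 vanish.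

Step 13
Reactants: 22 5,7-bis(benzyloxy)-2-{4-[2-(benzyloxy)-4-(5-(benzyloxy)-3-hydroxy-7-methoxy-4-oxo-4H-chromen-2-yl)phenoxy]-3-methoxyphenyl}-3-hydroxy-4H-chromen-4-one
Product: 23 3,5,7-trihydroxy-2-{4-[2-hydroxy-4-(3,5-dihydroxy-7-methoxy-4-oxo-4H-chromen-2-yl)phenoxy]-3-methoxyphenyl}-4H-chromen-4-one (CNP0190193.0)
Conditions: H2 (1 atm), Pd/C (10 %), THF–MeOH, rt; work-up under Ar
Reagents that add atoms: none
Why: Catalytic hydrogenolysis of the four aryl benzyl ethers; the tetrasubstituted C2=C3 bonds of the flavonols, the two methyl ethers and the diaryl ether are not touched under these conditions.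

## Compound list

1 | 4-fluoro-3-hydroxybenzaldehyde | O=Cc1ccc(F)c(O)c1 | starting material
2 | 3-(benzyloxy)-4-fluorobenzaldehyde | O=Cc1ccc(F)c(OCc2ccccc2)c1 | intermediate
3 | vanillin (4-hydroxy-3-methoxybenzaldehyde) | COc1cc(C=O)ccc1O | starting material
4 | 4-(dimethoxymethyl)-2-methoxyphenol | COc1cc(C(OC)OC)ccc1O | intermediate
5 | 3-(benzyloxy)-4-[4-(dimethoxymethyl)-2-methoxyphenoxy]benzaldehyde | COC(OC)c1ccc(Oc2ccc(C=O)cc2OCc2ccccc2)c(OC)c1 | intermediate
6 | (2E)-3-{3-(benzyloxy)-4-[4-(dimethoxymethyl)-2-methoxyphenoxy]phenyl}-N-methoxy-N-methylprop-2-enamide | CON(C)C(=O)/C=C/c1ccc(Oc2ccc(C(OC)OC)cc2OC)c(OCc2ccccc2)c1 | intermediate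
7 | 4-methoxy-6-methyl-2H-pyran-2-one | COC1=CC(=O)OC(C)=C1 | starting material
8 | 6-(lithiomethyl)-4-methoxy-2H-pyran-2-one (not isolated) | [Li]CC1=CC(OC)=CC(=O)O1 | intermediate
9 | 6-[(3E)-4-{3-(benzyloxy)-4-[4-(dimethoxymethyl)-2-methoxyphenoxy]phenyl}-2-oxobut-3-en-1-yl]-4-methoxy-2H-pyran-2-one | COC1=CC(=O)OC(CC(=O)/C=C/c2ccc(Oc3ccc(C(OC)OC)cc3OC)c(OCc3ccccc3)c2)=C1 | intermediate
10 | methyl (2E,8E)-9-{3-(benzyloxy)-4-[4-(dimethoxymethyl)-2-methoxyphenoxy]phenyl}-3-methoxy-5,7-dioxonona-2,8-dienoate, as its magnesium chelate (not isolated) | COC(=O)/C=C(/OC)CC(=O)CC(=O)/C=C/c1ccc(Oc2ccc(C(OC)OC)cc2OC)c(OCc2ccccc2)c1 | intermediate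
11 | (2E)-3-{3-(benzyloxy)-4-[4-(dimethoxymethyl)-2-methoxyphenoxy]phenyl}-1-(2,6-dihydroxy-4-methoxyphenyl)prop-2-en-1-one | COc1cc(O)c(C(=O)/C=C/c2ccc(Oc3ccc(C(OC)OC)cc3OC)c(OCc3ccccc3)c2)c(O)c1 | intermediate
12 | rac-2-{3-(benzyloxy)-4-[4-(dimethoxymethyl)-2-methoxyphenoxy]phenyl}-5-hydroxy-7-methoxy-2,3-dihydro-4H-chromen-4-one (not isolated) | COc1cc(O)c2C(=O)CC(c3ccc(Oc4ccc(C(OC)OC)cc4OC)c(OCc4ccccc4)c3)Oc2c1 | intermediate
13 | 2-{3-(benzyloxy)-4-[4-(dimethoxymethyl)-2-methoxyphenoxy]phenyl}-5-hydroxy-7-methoxy-4H-chromen-4-one (not isolated) | COc1cc(O)c2c(=O)cc(-c3ccc(Oc4ccc(C(OC)OC)cc4OC)c(OCc4ccccc4)c3)oc2c1 | intermediate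
14 | 4-[2-(benzyloxy)-4-(5-hydroxy-7-methoxy-4-oxo-4H-chromen-2-yl)phenoxy]-3-methoxybenzaldehyde | COc1cc(O)c2c(=O)cc(-c3ccc(Oc4ccc(C=O)cc4OC)c(OCc4ccccc4)c3)oc2c1 | intermediate
15 | 1-(2,4,6-trihydroxyphenyl)ethanone (2',4',6'-trihydroxyacetophenone) | CC(=O)c1c(O)cc(O)cc1O | starting material
16 | 1-[2,4-bis(benzyloxy)-6-hydroxyphenyl]ethanone | CC(=O)c1c(O)cc(OCc2ccccc2)cc1OCc1ccccc1 | intermediate
17 | 2-{3-(benzyloxy)-4-[4-((1E)-3-[2,4-bis(benzyloxy)-6-hydroxyphenyl]-3-oxoprop-1-en-1-yl)-2-methoxyphenoxy]phenyl}-5-hydroxy-7-methoxy-4H-chromen-4-one | COc1cc(O)c2c(=O)cc(-c3ccc(Oc4ccc(/C=C/C(=O)c5c(O)cc(OCc6ccccc6)cc5OCc5ccccc5)cc4OC)c(OCc4ccccc4)c3)oc2c1 | intermediate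
18 | rac-5,7-bis(benzyloxy)-2-{4-[2-(benzyloxy)-4-(5-hydroxy-7-methoxy-4-oxo-4H-chromen-2-yl)phenoxy]-3-methoxyphenyl}-2,3-dihydro-4H-chromen-4-one (not isolated) | COc1cc(O)c2c(=O)cc(-c3ccc(Oc4ccc(C5CC(=O)c6c(OCc7ccccc7)cc(OCc7ccccc7)cc6O5)cc4OC)c(OCc4ccccc4)c3)oc2c1 | intermediate
19 | 5,7-bis(benzyloxy)-2-{4-[2-(benzyloxy)-4-(5-hydroxy-7-methoxy-4-oxo-4H-chromen-2-yl)phenoxy]-3-methoxyphenyl}-4H-chromen-4-one | COc1cc(O)c2c(=O)cc(-c3ccc(Oc4ccc(-c5cc(=O)c6c(OCc7ccccc7)cc(OCc7ccccc7)cc6o5)cc4OC)c(OCc4ccccc4)c3)oc2c1 | intermediate
20 | 5,7-bis(benzyloxy)-2-{4-[2-(benzyloxy)-4-(5-(benzyloxy)-7-methoxy-4-oxo-4H-chromen-2-yl)phenoxy]-3-methoxyphenyl}-4H-chromen-4-one | COc1cc(OCc2ccccc2)c2c(=O)cc(-c3ccc(Oc4ccc(-c5cc(=O)c6c(OCc7ccccc7)cc(OCc7ccccc7)cc6o5)cc4OC)c(OCc4ccccc4)c3)oc2c1 | intermediate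
21 | bis(2,3-epoxide) of 20, both chromenone C2=C3 bonds epoxidised, mixture of diastereomers (not isolated) | O=C1C2OC2(c2ccc(Oc3ccc(C45OC4C(=O)c4c(OCc6ccccc6)cc(OCc6ccccc6)cc4O5)cc3OC)c(OCc3ccccc3)c2)Oc2cc(OC)cc(OCc3ccccc3)c12 | intermediate
22 | 5,7-bis(benzyloxy)-2-{4-[2-(benzyloxy)-4-(5-(benzyloxy)-3-hydroxy-7-methoxy-4-oxo-4H-chromen-2-yl)phenoxy]-3-methoxyphenyl}-3-hydroxy-4H-chromen-4-one | COc1cc(OCc2ccccc2)c2c(=O)c(O)c(-c3ccc(Oc4ccc(-c5oc6cc(OCc7ccccc7)cc(OCc7ccccc7)c6c(=O)c5O)cc4OC)c(OCc4ccccc4)c3)oc2c1 | intermediate
23 | 3,5,7-trihydroxy-2-{4-[2-hydroxy-4-(3,5-dihydroxy-7-methoxy-4-oxo-4H-chromen-2-yl)phenoxy]-3-methoxyphenyl}-4H-chromen-4-one (CNP0190193.0) | COc1cc(O)c2c(=O)c(O)c(-c3ccc(Oc4ccc(-c5oc6cc(O)cc(O)c6c(=O)c5O)cc4OC)c(O)c3)oc2c1 | target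

## Step count and least certain steps

Total step count: 13. Longest linear sequence: 11 steps (steps 1, 3, 4, 5, 6, 7, 9, 10, 11, 12, 13 from compound 1; the same length from compound 3 through step 2). Steps 2 and 8 are side branches.

Step 6 (key step). Three things can go wrong. The lactone may fail to open, because the side-chain enolate pushes electron density into the pyranone and makes its carbonyl a poor acceptor for methoxide. The open chain 10 may fragment by retro-Claisen attack of methoxide on one of the ketones. The enol ether double bond may move out of conjugation, after which C2 can close onto the C7 ketone in an aldol sense and give a resorcylate-type ring instead of the phloroglucinol. The fallback gives up building ring A and buys it. It sets out from aldehyde 5. Commercial 1-(2,6-dihydroxy-4-methoxyphenyl)ethanone F1 would be protected at one phenol with MOMCl and iPr2NEt in CH2Cl2 to give 1-[2-hydroxy-4-methoxy-6-(methoxymethoxy)phenyl]ethanone F2; the second phenol is chelated and stays free. Claisen–Schmidt condensation of F2 with 5 (KOH, EtOH) would give the chalcone F3. Aqueous HCl in THF–MeOH would remove the methoxymethyl group and the acetal to give the dihydroxychalcone aldehyde F4, and I2 in DMSO at 120 °C would close and dehydrogenate it. The fallback returns to the route at compound 14.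

Step 5. The risks are deprotonation of 7 at a ring position instead of the methyl group, conjugate addition of 8 to the cinnamamide in place of 1,2-addition, and proton transfer that stops the acylation. The fallback replaces acylation by aldol addition and oxidation. It sets out from amide 6, which iBu2AlH in THF at −78 °C would reduce to the enal F5. Lithiated pyranone 8 would add to the aldehyde carbonyl of F5 at −78 °C, a well-used reaction of this anion with cinnamaldehydes, to give the racemic allylic alcohol F6. MnO2 in CH2Cl2 would oxidise F6 to the ketone, and the fallback returns at compound 9.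

Step 12. The second, electron-poor C2=C3 bond may be oxidised incompletely. The dioxirane may oxidise benzylic C–H bonds of the four benzyl ethers during the long reaction time. If traces of acid open an epoxide early, the first-formed 3-hydroxy enol, which is more electron-rich than a flavone, would be over-oxidised by the remaining oxidant. The fallback uses deprotonation instead of electrophilic oxidation. It sets out from compound 20. LiN(iPr)2 in THF at −78 °C would lithiate both C3 positions, B(OMe)3 would trap them as the bis(dimethyl boronate) F7 (not isolated), and H2O2 with AcOH would oxidise both C–B bonds. The fallback returns at compound 22.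

Step 3. The substitution may be slow because the benzyloxy group ortho to fluorine adds steric and electronic hindrance, and at the temperature then needed the phenoxide of 4 may ionise at its acetal carbon and decompose. The fallback moves the acetalisation to a stage without a free phenol and uses a nitrile as the activating group. It sets out from vanillin 3. Commercial 4-fluoro-3-hydroxybenzonitrile F8 would be benzylated (BnBr, K2CO3, DMF) to 3-(benzyloxy)-4-fluorobenzonitrile F9. Substitution of its fluoride by the robust phenoxide of 3 (K2CO3, DMSO, 130 °C) would give the diaryl ether aldehyde nitrile F10. Acetalisation (HC(OMe)3, MeOH, TsOH cat.) would give the acetal nitrile F11. Reduction of the nitrile with iBu2AlH in toluene at −78 °C, followed by work-up with aqueous KNaC4H4O6 and wet silica gel, would return the route to compound 5.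

## Further compounds

F1 | step 6 | 1-(2,6-dihydroxy-4-methoxyphenyl)ethanone (purchased for the fallback) | CC(=O)c1c(O)cc(OC)cc1O
F2 | step 6 | 1-[2-hydroxy-4-methoxy-6-(methoxymethoxy)phenyl]ethanone | COCOc1cc(OC)cc(O)c1C(C)=O
F3 | step 6 | (2E)-3-{3-(benzyloxy)-4-[4-(dimethoxymethyl)-2-methoxyphenoxy]phenyl}-1-[2-hydroxy-4-methoxy-6-(methoxymethoxy)phenyl]prop-2-en-1-one | COCOc1cc(OC)cc(O)c1C(=O)/C=C/c1ccc(Oc2ccc(C(OC)OC)cc2OC)c(OCc2ccccc2)c1
F4 | step 6 | 4-{2-(benzyloxy)-4-[(1E)-3-(2,6-dihydroxy-4-methoxyphenyl)-3-oxoprop-1-en-1-yl]phenoxy}-3-methoxybenzaldehyde | COc1cc(O)c(C(=O)/C=C/c2ccc(Oc3ccc(C=O)cc3OC)c(OCc3ccccc3)c2)c(O)c1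
F5 | step 5 | (2E)-3-{3-(benzyloxy)-4-[4-(dimethoxymethyl)-2-methoxyphenoxy]phenyl}prop-2-enal | O=C/C=C/c1ccc(Oc2ccc(C(OC)OC)cc2OC)c(OCc2ccccc2)c1
F6 | step 5 | rac-6-[(3E)-4-{3-(benzyloxy)-4-[4-(dimethoxymethyl)-2-methoxyphenoxy]phenyl}-2-hydroxybut-3-en-1-yl]-4-methoxy-2H-pyran-2-one | COC1=CC(=O)OC(CC(O)/C=C/c2ccc(Oc3ccc(C(OC)OC)cc3OC)c(OCc3ccccc3)c2)=C1
F7 | step 12 | bis(dimethyl boronate) of 20, a B(OMe)2 group at C3 of each chromenone (not isolated) | COc1cc(OCc2ccccc2)c2c(=O)c(B(OC)OC)c(-c3ccc(Oc4ccc(-c5oc6cc(OCc7ccccc7)cc(OCc7ccccc7)c6c(=O)c5B(OC)OC)cc4OC)c(OCc4ccccc4)c3)oc2c1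
F8 | step 3 | 4-fluoro-3-hydroxybenzonitrile (purchased for the fallback) | N#Cc1ccc(F)c(O)c1
F9 | step 3 | 3-(benzyloxy)-4-fluorobenzonitrile | N#Cc1ccc(F)c(OCc2ccccc2)c1
F10 | step 3 | 3-(benzyloxy)-4-(4-formyl-2-methoxyphenoxy)benzonitrile | COc1cc(C=O)ccc1Oc1ccc(C#N)cc1OCc1ccccc1
F11 | step 3 | 3-(benzyloxy)-4-[4-(dimethoxymethyl)-2-methoxyphenoxy]benzonitrile | COC(OC)c1ccc(Oc2ccc(C#N)cc2OCc2ccccc2)c(OC)c1
A1 | alternative 1 | 3,5,7-tris(benzyloxy)-2-[4-(furan-3-yloxy)-3-methoxyphenyl]-4H-chromen-4-one | COc1cc(-c2oc3cc(OCc4ccccc4)cc(OCc4ccccc4)c3c(=O)c2OCc2ccccc2)ccc1Oc1ccoc1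
A2 | alternative 1 | methyl propiolate | C#CC(=O)OC
A3 | alternative 1 | methyl 3-hydroxy-4-{2-methoxy-4-[3,5,7-tris(benzyloxy)-4-oxo-4H-chromen-2-yl]phenoxy}benzoate | COC(=O)c1ccc(Oc2ccc(-c3oc4cc(OCc5ccccc5)cc(OCc5ccccc5)c4c(=O)c3OCc3ccccc3)cc2OC)c(O)c1
A4 | alternative 2 | rac-2-(benzyloxy)-1-{4-[2-(benzyloxy)-4-(3-(benzyloxy)-5,7-dimethoxy-4-oxo-4H-chromen-2-yl)phenoxy]-3-methoxyphenyl}-3-(2,4,6-trifluorophenyl)propane-1,3-dione | O=C(c1c(F)cc(F)cc1F)C(OCc1ccccc1)C(=O)c1ccc(Oc2ccc(-c3oc4cc(OC)cc(OC)c4c(=O)c3OCc3ccccc3)cc2OCc2ccccc2)c(OC)c1
A5 | alternative 2 | sodium benzyloxide | [Na+].[O-]Cc1ccccc1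
A6 | alternative 2 | 3,5,7-tris(benzyloxy)-2-{4-[2-(benzyloxy)-4-(3-(benzyloxy)-5,7-dimethoxy-4-oxo-4H-chromen-2-yl)phenoxy]-3-methoxyphenyl}-4H-chromen-4-one | O=c1c(OCc2ccccc2)c(-c2ccc(Oc3ccc(-c4oc5cc(OC)cc(OC)c5c(=O)c4OCc4ccccc4)cc3OCc3ccccc3)c(OC)c2)oc2cc(OCc3ccccc3)cc(OCc3ccccc3)c12
A7 | alternative 3 | 2-(benzyloxyacetyl)-3,5-dimethoxyphenyl 3-(benzyloxy)-4-{4-[(3,5-bis(benzyloxy)-2-(benzyloxyacetyl)phenoxy)carbonyl]-2-methoxyphenoxy}benzoate | COc1cc(OC)c(C(=O)COCc2ccccc2)c(OC(=O)c2ccc(Oc3ccc(C(=O)Oc4cc(OCc5ccccc5)cc(OCc5ccccc5)c4C(=O)COCc4ccccc4)cc3OC)c(OCc3ccccc3)c2)c1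
A8 | alternative 3 | bis(2-benzyloxy-1,3-diketone) with both ortho phenols free, both α carbons racemic | COc1cc(OC)c(C(=O)C(OCc2ccccc2)C(=O)c2ccc(Oc3ccc(C(=O)C(OCc4ccccc4)C(=O)c4c(O)cc(OCc5ccccc5)cc4OCc4ccccc4)cc3OC)c(OCc3ccccc3)c2)c(O)c1
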